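**Retrosynthetic overview**

1. Numbering: C1 = aroyl bridgehead, C2–C4 = enolised dione (prenyl on C3), C5 = lavandulyl bridgehead, C6 = CH2, C7 = prenyl methine, C8 = CMe2, C9 = bridging ketone; O2, O4, O9 are the oxygens on C2, C4, C9, also in the aromatic precursors.
2. Feature: once O2 is a methyl ether, C5 is the only carbon between two carbonyl carbons (C4, C9), and C6 is a CH2 linking C5 to C7. A thioacrylate (C7=C6H2) carried on C1 through C8 therefore lets the C5 enol close ring A (C1–C8–C7–C6–C5–C9).
3. Disconnections: target ⇒ C7 thioester (prenyl by reduction and two Wittig steps) ⇒ [C5–C6, 6-endo Michael] C1-quaternary dearomatised trione ⇒ [C1–C8, dearomative Claisen shift from O9] hexasubstituted aryl 2-(ethylthiocarbonyl)prenyl ether.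
4. The arene is built on 5-methoxyresorcinol by three ring metalations that use its symmetry: (S)-lavandulyl (Negishi) between the two MOM ethers, then prenyl and the aroyl group on the two equivalent positions. O9 is then the carbonyl-chelated phenol and O4 the free one, which tells them apart.
5. Ring order: the benzene ring becomes the C1–C2–C3–C4–C5–C9 ring on dearomatisation; ring A is the only ring formed, in the key step.

Key step: step 18

Remark 1: lipases acylate (R)-lavandulol faster than its antipode, with modest selectivity; the S alcohol is therefore taken as the unreacted fraction at high conversion.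
Remark 2: the sense of induction of the bisoxazoline–copper catalyst in step 17 cannot be read from the naphthol cases; the ligand antipode that leads to the C1 configuration of 26 is meant.
Remark 3: "(R)-lavandulyl" means (2R)-5-methyl-2-(prop-1-en-2-yl)hex-4-en-1-yl; it is the group of (S)-lavandulol, the descriptor changing only through the priority rule.

**Route**

Step 1
Reactants: 1 5-methoxyresorcinol
Product: 2 1-methoxy-3,5-bis(methoxymethoxy)benzene
Conditions: MOMCl, i-Pr2NEt, CH2Cl2, 0 °C → rt
Reagents that add atoms: chloromethyl methyl ether, COCCl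
Why: O-alkylation of both phenols (Williamson type) gives the bis-MOM ether, whose MOM groups direct the three ring metalations that follow.

Step 2
Reactants: 2 1-methoxy-3,5-bis(methoxymethoxy)benzene
Product: 4 2-iodo-5-methoxy-1,3-bis(methoxymethoxy)benzene, via aryllithium 3 (not isolated)
Conditions: n-BuLi, THF, 0 °C; then I2, −78 °C → rt
Reagents that add atoms: iodine, II
Why: Directed ortho-metalation takes place at the carbon flanked by both MOM ethers (cooperative chelation of lithium), and the aryllithium is iodinated.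

Step 3
Reactants: 5 (±)-lavandulol
Product: 6 (S)-lavandulol
Conditions: immobilised lipase B from Candida antarctica, vinyl acetate, t-BuOMe, 25 °C, to about 65 % conversion; chromatography
Reagents that add atoms: none
Why: Enzymatic kinetic resolution by transesterification should acylate the R alcohol faster, so the S alcohol, whose stereocentre becomes that of the C5 side chain, is recovered unreacted.

Step 4
Reactants: 6 (S)-lavandulol
Product: 7 (S)-lavandulyl iodide, (3S)-3-(iodomethyl)-2,6-dimethylhepta-1,5-diene
Conditions: I2, PPh3, imidazole, CH2Cl2, 0 °C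
Reagents that add atoms: iodine, II
Why: Appel-type iodination is an SN2 displacement at the primary carbon and leaves the neighbouring stereocentre untouched.

Step 5
Reactants: 7 (S)-lavandulyl iodide; 4 2-iodo-5-methoxy-1,3-bis(methoxymethoxy)benzene
Product: 9 5-methoxy-1,3-bis(methoxymethoxy)-2-[(R)-lavandulyl]benzene, via alkylzinc iodide 8 (not isolated)
Conditions: Zn dust, LiCl, THF, 40 °C; then 4, Pd(OAc)2 (2 mol %), SPhos (4 mol %), THF, 50 °C
Reagents that add atoms: none
Why: Negishi coupling of the primary alkylzinc iodide forms the aryl–CH2 bond with the β-stereocentre intact, as with other β-branched zinc reagents; a reductive alkylation with lavandulal is avoided because its α-centre is enolisable and allylic.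

Step 6
Reactants: 9 5-methoxy-1,3-bis(methoxymethoxy)-2-[(R)-lavandulyl]benzene
Product: 11 1-methoxy-3,5-bis(methoxymethoxy)-2-(3-methylbut-2-en-1-yl)-4-[(R)-lavandulyl]benzene, via aryllithium 10 (not isolated)
Conditions: n-BuLi, TMEDA, THF, −20 → 0 °C; then CuI (10 mol %), prenyl bromide, −78 °C → rt
Reagents that add atoms: prenyl bromide, CC(C)=CCBr
Why: Directed ortho-metalation between OMe and OMOM (the two free positions are equivalent by symmetry) is followed by copper-catalysed SN2 allylation with prenyl bromide.

Step 7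
Reactants: 12 methyl 3,4-dihydroxybenzoate
Product: 13 methyl 3,4-bis(triisopropylsilyloxy)benzoate
Conditions: TIPSCl, imidazole, DMF, rt → 40 °C
Reagents that add atoms: chlorotriisopropylsilane, CC(C)[Si](Cl)(C(C)C)C(C)C
Why: Silylation of both catechol hydroxyls gives bulky aryl silyl ethers that should survive the bases, mild acids and ylides used later and are removed by fluoride at the end.

Step 8
Reactants: 13 methyl 3,4-bis(triisopropylsilyloxy)benzoate
Product: 14 N-methoxy-N-methyl-3,4-bis(triisopropylsilyloxy)benzamide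
Conditions: MeNH(OMe)·HCl, i-PrMgCl, THF, −20 → 0 °C
Reagents that add atoms: N,O-dimethylhydroxylamine hydrochloride, CNOC.Cl
Why: Aminolysis of the methyl ester by the magnesium amide gives the Weinreb amide.

Step 9
Reactants: 11 1-methoxy-3,5-bis(methoxymethoxy)-2-(3-methylbut-2-en-1-yl)-4-[(R)-lavandulyl]benzene; 14 N-methoxy-N-methyl-3,4-bis(triisopropylsilyloxy)benzamide
Product: 16 [3,4-bis(triisopropylsilyloxy)phenyl]{2-methoxy-4,6-bis(methoxymethoxy)-3-(3-methylbut-2-en-1-yl)-5-[(R)-lavandulyl]phenyl}methanone, via aryllithium 15 (not isolated)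
Conditions: n-BuLi, TMEDA, THF, −20 → 0 °C; then 14, −78 → 0 °C; aq. NH4Cl
Reagents that add atoms: none
Why: Directed ortho-metalation at the last ring position (chelation-assisted, hence faster than deprotonation of the prenyl CH2) and Weinreb ketone synthesis, whose chelated adduct stops at the ketone; MOM or silyl groups would not survive a Friedel–Crafts aroylation.

Step 10
Reactants: 16 the bis-MOM benzophenone
Product: 17 [3,4-bis(triisopropylsilyloxy)phenyl]{4,6-dihydroxy-2-methoxy-3-(3-methylbut-2-en-1-yl)-5-[(R)-lavandulyl]phenyl}methanone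
Conditions: HCl (1.25 M in MeOH), CH2Cl2, 0 °C → rt
Reagents that add atoms: none
Why: Acid-catalysed acetal exchange removes the two aryl MOM ethers while the aryl silyl ethers stay; dilute acid at or below rt should not add the freed phenols to the alkenes.

Step 11
Reactants: 17 the 4,6-dihydroxy benzophenone
Product: 18 [3,4-bis(triisopropylsilyloxy)phenyl]{6-hydroxy-2-methoxy-3-(3-methylbut-2-en-1-yl)-5-[(R)-lavandulyl]-4-(triisopropylsilyloxy)phenyl}methanone
Conditions: TIPSOTf (1.05 equiv), 2,6-lutidine, CH2Cl2, −78 → −20 °C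
Reagents that add atoms: triisopropylsilyl trifluoromethanesulfonate, CC(C)[Si](OS(=O)(=O)C(F)(F)F)(C(C)C)C(C)C
Why: Selective silylation: O9–H is held in a hydrogen bond to the aroyl carbonyl, so only the free O4–H reacts; the bulky O4 silyl group later shields C5 in step 17 and leaves as a silyl enol ether.

Step 12
Reactants: 19 diethyl isopropylidenemalonate
Product: 20 2-(ethoxycarbonyl)-3-methylbut-2-enoic acid
Conditions: KOH (1.0 equiv), EtOH, rt; then aq. HCl
Reagents that add atoms: potassium hydroxide, [K+].[OH-]
Why: Partial saponification: one of the two equivalent esters is hydrolysed and the carboxylate formed protects the other from hydroxide.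

Step 13
Reactants: 20 2-(ethoxycarbonyl)-3-methylbut-2-enoic acid
Product: 21 ethyl 2-(hydroxymethyl)-3-methylbut-2-enoate
Conditions: BH3·SMe2, THF, 0 °C → rt; MeOH, H2O
Reagents that add atoms: none
Why: Borane reduces the carboxylic acid chemoselectively (through the acyloxyborane) and leaves the ester and the electron-poor tetrasubstituted alkene.

Step 14
Reactants: 21 ethyl 2-(hydroxymethyl)-3-methylbut-2-enoate
Product: 22 S-ethyl 2-(hydroxymethyl)-3-methylbut-2-enethioate
Conditions: AlMe3, EtSH, CH2Cl2, 0 °C → rt; aq. HCl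
Reagents that add atoms: ethanethiol, CCS
Why: Ester-to-thioester exchange with Me2AlSEt; conjugate addition of the thiolate is blocked by the two β-methyl groups.

Step 15
Reactants: 22 S-ethyl 2-(hydroxymethyl)-3-methylbut-2-enethioate
Product: 23 S-ethyl 2-(bromomethyl)-3-methylbut-2-enethioate
Conditions: CBr4, PPh3, CH2Cl2, 0 °C
Reagents that add atoms: carbon tetrabromide, BrC(Br)(Br)Br
Why: Appel bromination (SN2 on the alkoxyphosphonium salt) of the primary allylic alcohol.

Step 16
Reactants: 18 the O4-silylated 6-hydroxy benzophenone; 23 S-ethyl 2-(bromomethyl)-3-methylbut-2-enethioate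
Product: 24 S-ethyl 2-({2-[3,4-bis(triisopropylsilyloxy)benzoyl]-3-methoxy-4-(3-methylbut-2-en-1-yl)-6-[(R)-lavandulyl]-5-(triisopropylsilyloxy)phenoxy}methyl)-3-methylbut-2-enethioate
Conditions: K2CO3, DMF, rt
Reagents that add atoms: none
Why: Williamson ether synthesis: the only free phenoxide (O9) displaces the primary allylic bromide by SN2, the tetrasubstituted alkene terminus being too hindered for SN2′ attack.

Step 17
Reactants: 24 the aryl 2-(ethylthiocarbonyl)prenyl ether
Product: 26 dearomatised enolised trione with C1 quaternary (S at C1; 3,4-bis(triisopropylsilyloxy)benzoyl and 1,1-dimethyl-2-(ethylthiocarbonyl)allyl on C1; OMe on C2; prenyl on C3; C4=O; (R)-lavandulyl on C5; C9 enol), via silyl dienone 25 (not isolated)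
Conditions: Cu(OTf)2 (10 mol %), tBu-box (11 mol %, using the enantiomer that gives S at C1), MS 4 Å, CH2Cl2, −20 °C → rt; then 0.5 M HCl–THF, 0 °C
Reagents that add atoms: none
Why: Proposed new method: the bisoxazoline–copper Lewis acid binds O9 and the aroyl oxygen in a six-membered chelate, which weakens the O9–CH2 bond and holds the C9=C1 double bond inside the chelate, so the [3,3] shift (aromatic Claisen rearrangement with dearomatisation) should deliver the CMe2 terminus to C1 and not to C5, which is also shielded by the flanking O4 silyl group; the ligand covers one face of C1 and so sets this stereocentre under catalyst control, the remote lavandulyl centre having no influence; the closest known reaction types are the bisoxazoline–copper-catalysed Claisen rearrangement of 2-alkoxycarbonyl allyl vinyl ethers, the chiral copper- or cobalt-catalysed dearomative Claisen rearrangement of allyl 2-naphthyl ethers carrying a 1-carbonyl group, and the thermal Claisen shift of fully substituted phloroglucinol allyl ethers to cyclohexadienones; dilute acid then hydrolyses the vinylogous silyl ester 25 to 26.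

Step 18
Reactants: 26 the C1-quaternary enolised trione
Product: 27 bicyclo[3.3.1]nonane C2 methyl enol ether with an exo S-ethyl thioester on C7 (C1 and C5 as in 33; catechol as bis-TIPS ether)
Conditions: DBU (1.5 equiv), MeCN, 0 °C → rt
Reagents that add atoms: none
Why: DBU deprotonates the enolised C4/C9 dione of 26 (a vinylogous acid) and the central carbon C5 of the enolate adds to C6, the CH2 terminus of the thioacrylate carried on C1 through C8, after which the thioester enolate is protonated at C7 (intramolecular Michael addition). The closest known reaction is the ring-closing stage of the alkylative dearomatisation–annulation of acylphloroglucinols with 2-(acyloxymethyl)acrylates or -acroleins, where a ring 1,3-dicarbonyl carbon closes the same bicycle onto an α-substituted acrylate. Ring A (C1, C8, C7, C6, C5, C9) closes in the 6-endo-trig mode, the C6=C7 alkene lying inside the new ring and the tether standing axial on the sp3 carbon C1. C5 is controlled by C1, because the three-atom tether can reach C5 only on the ring face on which it stands, so the bridge is cis and the C1 configuration from step 17 is copied to C5. C7 is set thermodynamically: DBU removes and returns the acidic thioester α-proton until the thioester sits exo, equatorial on chair ring A and turned away from the C2–C3–C4 bridge. The step needs C5 to react rather than C3 or an enolate oxygen; the O2 methyl ether keeps C3 a non-nucleophilic enol ether carbon, and closure through oxygen is a reversible oxa-Michael addition that drains into the C–C bonded product.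

Step 19
Reactants: 27 the bicyclic exo thioester
Product: 28 the bicyclic C7-exo aldehyde (C7–CHO)
Conditions: Et3SiH, Pd on CaCO3 poisoned with Pb(OAc)2 (10 mol % Pd), acetone, rt
Reagents that add atoms: none
Why: Fukuyama reduction (Pd insertion into the acyl–S bond, then hydride transfer from the silane) spares the ketones and the vinylogous ester and, on the lead-poisoned catalyst, should spare the alkenes; the exo aldehyde is the equatorial, stable C7 epimer.

Step 20
Reactants: 28 the bicyclic C7-exo aldehyde
Product: 29 the C7 2-methoxyvinyl compound (E/Z mixture)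
Conditions: MeOCH2PPh3Cl, KN(SiMe3)2, THF, 0 °C; then 28, −78 °C → rt
Reagents that add atoms: (methoxymethyl)triphenylphosphonium chloride, COC[P+](c1ccccc1)(c1ccccc1)c1ccccc1.[Cl-]
Why: Wittig reaction at the only unhindered carbonyl group (C9 and the aroyl ketone are flanked by quaternary carbons, C4 is a vinylogous ester carbonyl); the alkene geometry is of no consequence.

Step 21
Reactants: 29 the C7 2-methoxyvinyl compound
Product: 30 the homologated aldehyde (C7–CH2–CHO)
Conditions: TsOH·H2O (20 mol %), acetone–H2O, rt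
Reagents that add atoms: water, O
Why: Acid hydrolysis of the electron-rich aldehyde enol ether (C-protonation, hemiacetal collapse) should be much faster than that of the push–pull C2 methyl enol ether; from here C7 is no longer α to a carbonyl and is fixed.

Step 22
Reactants: 30 the homologated aldehyde
Product: 31 the C7-prenyl bicycle (C2 methyl enol ether; catechol as bis-TIPS ether)
Conditions: i-PrPPh3I, n-BuLi, THF, 0 °C; then 30, −78 °C → rt
Reagents that add atoms: isopropyltriphenylphosphonium iodide, CC(C)[P+](c1ccccc1)(c1ccccc1)c1ccccc1.[I-]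
Why: Wittig olefination with the isopropylidene ylide completes the C7 prenyl group.

Step 23
Reactants: 31 the C7-prenyl bicycle
Product: 32 the C2 enol with the catechol still as bis-TIPS ether
Conditions: LiCl, DMSO, 120 °C; aq. HCl work-up
Reagents that add atoms: none
Why: Nucleophilic demethylation of the vinylogous methyl ester (SN2 attack of chloride at the methyl group, Krapcho type) frees the enol without acid, so it cannot add to the isopropenyl or prenyl alkenes; any loss of aryl silyl groups here is made good in step 24.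

Step 24
Reactants: 32 the bis-TIPS enol
Product: 33 target, (1S,5R,7S)-1-(3,4-dihydroxybenzoyl)-2-hydroxy-8,8-dimethyl-3,7-bis(3-methylbut-2-en-1-yl)-5-[(R)-lavandulyl]bicyclo[3.3.1]non-2-ene-4,9-dione
Conditions: Bu4NF, AcOH, THF, 0 °C
Reagents that add atoms: none
Why: Fluoride desilylation of the two aryl silyl ethers under acetic acid buffering touches no stereocentre.

**Compound list**

1 | 5-methoxyresorcinol | COc1cc(O)cc(O)c1 | starting material
2 | 1-methoxy-3,5-bis(methoxymethoxy)benzene | COCOc1cc(OC)cc(OCOC)c1 | intermediate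
3 | [4-methoxy-2,6-bis(methoxymethoxy)phenyl]lithium | [Li]c1c(OCOC)cc(OC)cc1OCOC | intermediate
4 | 2-iodo-5-methoxy-1,3-bis(methoxymethoxy)benzene | COCOc1cc(OC)cc(OCOC)c1I | intermediate
5 | (±)-lavandulol | C=C(C)C(CO)CC=C(C)C | starting material
6 | (S)-lavandulol | C=C(C)[C@H](CC=C(C)C)CO | intermediate
7 | (S)-lavandulyl iodide | C=C(C)[C@H](CC=C(C)C)CI | intermediate
8 | (S)-lavandulylzinc iodide | C=C(C)[C@H](CC=C(C)C)C[Zn]I | intermediate
9 | 5-methoxy-1,3-bis(methoxymethoxy)-2-[(R)-lavandulyl]benzene | C=C(C)[C@H](CC=C(C)C)Cc1c(OCOC)cc(OC)cc1OCOC | intermediate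
10 | aryllithium from 9 (Li between OMe and OMOM) | C=C(C)[C@H](CC=C(C)C)Cc1c(OCOC)c([Li])c(OC)cc1OCOC | intermediate
11 | 1-methoxy-3,5-bis(methoxymethoxy)-2-(3-methylbut-2-en-1-yl)-4-[(R)-lavandulyl]benzene | C=C(C)[C@H](CC=C(C)C)Cc1c(OCOC)c(CC=C(C)C)c(OC)cc1OCOC | intermediate
12 | methyl 3,4-dihydroxybenzoate | COC(=O)c1ccc(O)c(O)c1 | starting material
13 | methyl 3,4-bis(triisopropylsilyloxy)benzoate | COC(=O)c1ccc(O[Si](C(C)C)(C(C)C)C(C)C)c(O[Si](C(C)C)(C(C)C)C(C)C)c1 | intermediate
14 | N-methoxy-N-methyl-3,4-bis(triisopropylsilyloxy)benzamide | CON(C)C(=O)c1ccc(O[Si](C(C)C)(C(C)C)C(C)C)c(O[Si](C(C)C)(C(C)C)C(C)C)c1 | intermediate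
15 | aryllithium from 11 (Li at the last ring position) | C=C(C)[C@H](CC=C(C)C)Cc1c(OCOC)c(CC=C(C)C)c(OC)c([Li])c1OCOC | intermediate
16 | benzophenone with ring MOM ethers on O4 and O9 | C=C(C)[C@H](CC=C(C)C)Cc1c(OCOC)c(CC=C(C)C)c(OC)c(C(=O)c2ccc(O[Si](C(C)C)(C(C)C)C(C)C)c(O[Si](C(C)C)(C(C)C)C(C)C)c2)c1OCOC | intermediate
17 | benzophenone with free O4–H and O9–H | C=C(C)[C@H](CC=C(C)C)Cc1c(O)c(CC=C(C)C)c(OC)c(C(=O)c2ccc(O[Si](C(C)C)(C(C)C)C(C)C)c(O[Si](C(C)C)(C(C)C)C(C)C)c2)c1O | intermediate
18 | benzophenone with O4–TIPS and free O9–H | C=C(C)[C@H](CC=C(C)C)Cc1c(O[Si](C(C)C)(C(C)C)C(C)C)c(CC=C(C)C)c(OC)c(C(=O)c2ccc(O[Si](C(C)C)(C(C)C)C(C)C)c(O[Si](C(C)C)(C(C)C)C(C)C)c2)c1O | intermediate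
19 | diethyl isopropylidenemalonate | CCOC(=O)C(=C(C)C)C(=O)OCC | starting material
20 | 2-(ethoxycarbonyl)-3-methylbut-2-enoic acid | CCOC(=O)C(=C(C)C)C(=O)O | intermediate
21 | ethyl 2-(hydroxymethyl)-3-methylbut-2-enoate | CCOC(=O)C(CO)=C(C)C | intermediate
22 | S-ethyl 2-(hydroxymethyl)-3-methylbut-2-enethioate | CCSC(=O)C(CO)=C(C)C | intermediate
23 | S-ethyl 2-(bromomethyl)-3-methylbut-2-enethioate | CCSC(=O)C(CBr)=C(C)C | intermediate
24 | aryl 2-(ethylthiocarbonyl)prenyl ether (allyl group on O9) | C=C(C)[C@H](CC=C(C)C)Cc1c(O[Si](C(C)C)(C(C)C)C(C)C)c(CC=C(C)C)c(OC)c(C(=O)c2ccc(O[Si](C(C)C)(C(C)C)C(C)C)c(O[Si](C(C)C)(C(C)C)C(C)C)c2)c1OCC(C(=O)SCC)=C(C)C | intermediate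
25 | C1-quaternary cyclohexadienone with O4 silyl enol ether (C1 as in 26) | C=C(C)[C@H](CC=C(C)C)CC1=C(O[Si](C(C)C)(C(C)C)C(C)C)C(CC=C(C)C)=C(OC)[C@](C(=O)c2ccc(O[Si](C(C)C)(C(C)C)C(C)C)c(O[Si](C(C)C)(C(C)C)C(C)C)c2)(C(C)(C)C(=C)C(=O)SCC)C1=O | intermediate
26 | C1-quaternary enolised trione, precursor of the key step (S at C1) | C=C(C)[C@H](CC=C(C)C)CC1=C(O)[C@@](C(=O)c2ccc(O[Si](C(C)C)(C(C)C)C(C)C)c(O[Si](C(C)C)(C(C)C)C(C)C)c2)(C(C)(C)C(=C)C(=O)SCC)C(OC)=C(CC=C(C)C)C1=O | intermediate
27 | bicyclic C2 methyl enol ether with C7-exo S-ethyl thioester | C=C(C)[C@H](CC=C(C)C)C[C@]12C[C@H](C(=O)SCC)C(C)(C)[C@](C(=O)c3ccc(O[Si](C(C)C)(C(C)C)C(C)C)c(O[Si](C(C)C)(C(C)C)C(C)C)c3)(C1=O)C(OC)=C(CC=C(C)C)C2=O | intermediate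
28 | bicyclic C7-exo aldehyde | C=C(C)[C@H](CC=C(C)C)C[C@]12C[C@H](C=O)C(C)(C)[C@](C(=O)c3ccc(O[Si](C(C)C)(C(C)C)C(C)C)c(O[Si](C(C)C)(C(C)C)C(C)C)c3)(C1=O)C(OC)=C(CC=C(C)C)C2=O | intermediate
29 | bicyclic C7 2-methoxyvinyl compound (E/Z) | C=C(C)[C@H](CC=C(C)C)C[C@]12C[C@H](C=COC)C(C)(C)[C@](C(=O)c3ccc(O[Si](C(C)C)(C(C)C)C(C)C)c(O[Si](C(C)C)(C(C)C)C(C)C)c3)(C1=O)C(OC)=C(CC=C(C)C)C2=O | intermediate
30 | bicyclic C7–CH2–CHO aldehyde | C=C(C)[C@H](CC=C(C)C)C[C@]12C[C@H](CC=O)C(C)(C)[C@](C(=O)c3ccc(O[Si](C(C)C)(C(C)C)C(C)C)c(O[Si](C(C)C)(C(C)C)C(C)C)c3)(C1=O)C(OC)=C(CC=C(C)C)C2=O | intermediate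
31 | C7-prenyl bicycle, C2 methyl enol ether, bis-TIPS catechol | C=C(C)[C@H](CC=C(C)C)C[C@]12C[C@H](CC=C(C)C)C(C)(C)[C@](C(=O)c3ccc(O[Si](C(C)C)(C(C)C)C(C)C)c(O[Si](C(C)C)(C(C)C)C(C)C)c3)(C1=O)C(OC)=C(CC=C(C)C)C2=O | intermediate
32 | C2 enol, bis-TIPS catechol | C=C(C)[C@H](CC=C(C)C)C[C@]12C[C@H](CC=C(C)C)C(C)(C)[C@](C(=O)c3ccc(O[Si](C(C)C)(C(C)C)C(C)C)c(O[Si](C(C)C)(C(C)C)C(C)C)c3)(C1=O)C(O)=C(CC=C(C)C)C2=O | intermediate
33 | CNP0425478.2 | C=C(C)[C@H](CC=C(C)C)C[C@]12C[C@H](CC=C(C)C)C(C)(C)[C@](C(=O)c3ccc(O)c(O)c3)(C1=O)C(O)=C(CC=C(C)C)C2=O | target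

**Step count and risks**

Total step count: 24. Longest linear sequence: 16 steps (steps 1, 2, 5, 6, 9, 10, 11, 16–24).

Steps most likely to fail:

Step 17 (the step marked as a proposed new method). What may go wrong: the chelated ether may shift its allyl group to C5 instead of C1; the 1,3-diketone product may hold the copper so that the catalyst does not turn over; the facial bias may be small so that both C1 epimers form; and on warming the strained C1–C8 bond may move on by a Cope shift. The fallback gives up catalyst control and uses the uncatalysed dearomatising ortho-Claisen shift known for fully substituted phloroglucinol allyl ethers. It sets out from 24, which is heated briefly (toluene, 110–120 °C, BHT) and hydrolysed as in step 17. This should give 26 together with its C1 epimer, the C1-epimeric enolised trione F2, formed through the C1-epimeric silyl dienone F1. The mixture is cyclised with DBU as in step 18, the rigid diastereomeric bicycle F3 is removed by preparative HPLC, and the route is re-entered at 27. Dienone from a shift to C5 cannot aromatise and is returned to 24 on reheating.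

Step 18. What may go wrong: protonation of the thioester enolate on the open exo face may leave the thioester endo, and the hindered α-proton may then not be removed again by DBU, so that no equilibration to the exo epimer takes place. The fallback moves the correction of C7 one stage on and uses known chemistry. It sets out from 26; the endo thioester F4 is accepted and reduced under the conditions of step 19 to the endo aldehyde F5. The aldehyde α-proton is far more acidic and is equilibrated with DBU in CH2Cl2 (or K2CO3 in MeOH) to the exo epimer; the route is re-entered at 28.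

Step 5. What may go wrong: oxidative addition and reductive elimination at the doubly ortho-substituted aryl iodide may be slow, so that β-hydride elimination from the alkylpalladium or protodeiodination takes over. The fallback inverts the polarity. It sets out from 2, which is lithiated as in step 2 to aryllithium 3 and alkylated directly with iodide 7 (THF–DMPU, −78 °C → rt), the classical SN2 alkylation of 2-lithioresorcinol diethers. The route is re-entered at 9 and no new compound is made.

Further compounds
F1 | step 17 | C1-epimeric silyl dienone (C1 epimer of 25) | C=C(C)[C@H](CC=C(C)C)CC1=C(O[Si](C(C)C)(C(C)C)C(C)C)C(CC=C(C)C)=C(OC)[C@@](C(=O)c2ccc(O[Si](C(C)C)(C(C)C)C(C)C)c(O[Si](C(C)C)(C(C)C)C(C)C)c2)(C(C)(C)C(=C)C(=O)SCC)C1=O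
F2 | step 17 | C1-epimeric enolised trione (C1 epimer of 26) | C=C(C)[C@H](CC=C(C)C)CC1=C(O)[C@](C(=O)c2ccc(O[Si](C(C)C)(C(C)C)C(C)C)c(O[Si](C(C)C)(C(C)C)C(C)C)c2)(C(C)(C)C(=C)C(=O)SCC)C(OC)=C(CC=C(C)C)C1=O
F3 | step 17 | diastereomeric bicyclic exo thioester (C1, C5 and C7 all inverted relative to 27) | C=C(C)[C@H](CC=C(C)C)C[C@@]12C[C@@H](C(=O)SCC)C(C)(C)[C@@](C(=O)c3ccc(O[Si](C(C)C)(C(C)C)C(C)C)c(O[Si](C(C)C)(C(C)C)C(C)C)c3)(C1=O)C(OC)=C(CC=C(C)C)C2=O
F4 | step 18 | bicyclic C7-endo thioester (C7 epimer of 27) | C=C(C)[C@H](CC=C(C)C)C[C@]12C[C@@H](C(=O)SCC)C(C)(C)[C@](C(=O)c3ccc(O[Si](C(C)C)(C(C)C)C(C)C)c(O[Si](C(C)C)(C(C)C)C(C)C)c3)(C1=O)C(OC)=C(CC=C(C)C)C2=O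
F5 | step 18 | bicyclic C7-endo aldehyde (C7 epimer of 28) | C=C(C)[C@H](CC=C(C)C)C[C@]12C[C@@H](C=O)C(C)(C)[C@](C(=O)c3ccc(O[Si](C(C)C)(C(C)C)C(C)C)c(O[Si](C(C)C)(C(C)C)C(C)C)c3)(C1=O)C(OC)=C(CC=C(C)C)C2=O
F0 | step 5 | none | none
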